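**Retrosynthetic overview**
- The target comes from its bis(benzyl ether) by hydrogenolysis. Both tetrahydrofuran rings come from an acyclic 1,4-diaryl-1,4-bis(silyloxy)butane carrying two primary mesylates, by fluoride-triggered SN2 etherification with retention at both benzylic carbons.
- That butane comes from a trans-3,4-disubstituted γ-butyrolactone by hydride reduction. The key disconnection is the C3–carbinol bond of this lactone: an intermolecular aldol of a lactone enolate with 3-(benzyloxy)-4,5-dimethoxybenzaldehyde, the carbinol centre then being corrected by oxidation and chelation-controlled reduction.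
- The 4-substituted lactone comes from an Evans syn-aldol of (S)-4-benzyl-3-(pent-4-enoyl)oxazolidin-2-one with O-benzylvanillin, followed by silylation, reductive auxiliary removal, alkene cleavage and lactol oxidation.
- Ring order: a temporary γ-lactone (steps 5–6, opened in step 12), then ring A (tetrahydrofuran with the guaiacyl-type aryl) and ring B (tetrahydrofuran with the trioxygenated aryl) together in step 14.

Abbreviations in names: ArA = 4-(benzyloxy)-3-methoxyphenyl; ArB = 3-(benzyloxy)-4,5-dimethoxyphenyl; TBS = tert-butyldimethylsilyl.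

Assumption: 1, 2, 5 and 14 are bought; lactol 12 and aldol 17 are carried on as epimer mixtures because the centre concerned is erased in the following step.

**Route**

Step 1
Reactants: 1 (S)-4-benzyloxazolidin-2-one; 2 pent-4-enoyl chloride
Product: 4 (S)-4-benzyl-3-(pent-4-enoyl)oxazolidin-2-one, via N-lithio oxazolidinone 3 (not isolated)
Conditions: n-BuLi (1.05 equiv), THF, −78 °C; then 2, −78 → 0 °C
Reagents that add atoms: none
Why: N-acylation of the lithiated Evans oxazolidinone by an acid chloride, with the auxiliary stereocentre untouched.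

Step 2
Reactants: 4 (S)-4-benzyl-3-(pent-4-enoyl)oxazolidin-2-one; 5 4-(benzyloxy)-3-methoxybenzaldehyde
Product: 7 (S)-4-benzyl-3-{(2S)-2-[(S)-ArA(hydroxy)methyl]pent-4-enoyl}oxazolidin-2-one, via Z-boron enolate 6 (not isolated)
Conditions: Bu2BOTf, i-Pr2NEt, CH2Cl2, 0 → −78 °C; 5, −78 → 0 °C; then pH 7 buffer, MeOH, H2O2, 0 °C
Reagents that add atoms: none
Why: Evans syn-aldol reaction in which the Z-boron enolate adds through a Zimmerman–Traxler chair on the face opposite the benzyl group of the (S)-auxiliary, setting both new centres as (2S,3S), the syn relation that later places ArA exo.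

Step 3
Reactants: 7 (S)-4-benzyl-3-{(2S)-2-[(S)-ArA(hydroxy)methyl]pent-4-enoyl}oxazolidin-2-one
Product: 8 (S)-4-benzyl-3-{(2S)-2-[(S)-ArA(OTBS)methyl]pent-4-enoyl}oxazolidin-2-one
Conditions: TBSOTf, 2,6-lutidine, CH2Cl2, 0 °C
Reagents that add atoms: tert-butyldimethylsilyl triflate, CC(C)(C)[Si](C)(C)OS(=O)(=O)C(F)(F)F
Why: Silyl ether formation with a silyl triflate under buffered conditions masks the hindered benzylic alcohol for the later enolate and hydride steps and blocks retro-aldol, without touching a stereocentre.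

Step 4
Reactants: 8 (S)-4-benzyl-3-{(2S)-2-[(S)-ArA(OTBS)methyl]pent-4-enoyl}oxazolidin-2-one
Product: 9 (2R)-2-[(S)-ArA(OTBS)methyl]pent-4-en-1-ol
Conditions: LiBH4, H2O (1 equiv), Et2O, 0 °C
Reagents that add atoms: none
Why: Reductive cleavage of the imide by borohydride attack at the exocyclic carbonyl gives the primary alcohol without epimerising the α-centre (the descriptor changes to R only through priorities) and returns auxiliary 1.

Step 5
Reactants: 9 (2R)-2-[(S)-ArA(OTBS)methyl]pent-4-en-1-ol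
Product: 12 (4R)-4-[(S)-ArA(OTBS)methyl]tetrahydrofuran-2-ol (both anomers), via triol 10 (not isolated), via hydroxy aldehyde 11 (not isolated)
Conditions: OsO4 (2 mol%), NaIO4 (4 equiv), 2,6-lutidine, dioxane/H2O 3:1, rt
Reagents that add atoms: osmium tetroxide, O=[Os](=O)(=O)=O (delivers the new oxygen); sodium periodate, [Na+].[O-]I(=O)(=O)=O (terminal oxidant that restores it)
Why: Lemieux–Johnson oxidative cleavage of the terminal alkene spares the electron-rich arenes and benzyl ethers, and the freed aldehyde is trapped by the 1,4-hydroxyl as a five-membered lactol.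

Step 6
Reactants: 12 (4R)-4-[(S)-ArA(OTBS)methyl]tetrahydrofuran-2-ol
Product: 13 (4R)-4-[(S)-ArA(OTBS)methyl]dihydrofuran-2(3H)-one
Conditions: TEMPO (10 mol%), PhI(OAc)2, CH2Cl2, rt
Reagents that add atoms: none
Why: Oxoammonium (TEMPO) oxidation of a lactol to the γ-lactone is mild and near-neutral, so the benzylic silyl ether and benzyl ether survive and the anomeric mixture converges to one compound.

Step 7
Reactants: 14 3-hydroxy-4,5-dimethoxybenzaldehyde
Product: 15 3-(benzyloxy)-4,5-dimethoxybenzaldehyde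
Conditions: BnBr, K2CO3, DMF, rt
Reagents that add atoms: benzyl bromide, BrCc1ccccc1
Why: Williamson ether synthesis on the only phenol of the aldehyde.

Step 8
Reactants: 13 (4R)-4-[(S)-ArA(OTBS)methyl]dihydrofuran-2(3H)-one; 15 3-(benzyloxy)-4,5-dimethoxybenzaldehyde
Product: 17 (3S,4R)-3-[ArB(hydroxy)methyl]-4-[(S)-ArA(OTBS)methyl]dihydrofuran-2(3H)-one (both carbinol epimers), via lithium enolate 16 (not isolated)
Conditions: LiN(SiMe3)2 (1.1 equiv), THF, −78 °C; then 15, −78 °C; AcOH quench at −78 °C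
Reagents that add atoms: none
Why: Intermolecular aldol addition of the lactone lithium enolate to a non-enolisable aldehyde, in which the aldehyde approaches C3 anti to the bulky C4 substituent and so fixes the trans (3S,4R) relation, while the unselectively formed carbinol centre is corrected in steps 9 and 10.

Step 9
Reactants: 17 (3S,4R)-3-[ArB(hydroxy)methyl]-4-[(S)-ArA(OTBS)methyl]dihydrofuran-2(3H)-one
Product: 18 (3S,4R)-3-[3-(benzyloxy)-4,5-dimethoxybenzoyl]-4-[(S)-ArA(OTBS)methyl]dihydrofuran-2(3H)-one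
Conditions: Dess–Martin periodinane, pyridine, CH2Cl2, 0 °C → rt
Reagents that add atoms: none
Why: Dess–Martin oxidation converts both carbinol epimers into one β-keto lactone whose epimerisable C3 rests trans to the C4 substituent.

Step 10
Reactants: 18 (3S,4R)-3-[3-(benzyloxy)-4,5-dimethoxybenzoyl]-4-[(S)-ArA(OTBS)methyl]dihydrofuran-2(3H)-one
Product: 19 (3S,4R)-3-[(S)-ArB(hydroxy)methyl]-4-[(S)-ArA(OTBS)methyl]dihydrofuran-2(3H)-one
Conditions: Zn(BH4)2 (about 0.2 M in Et2O, made beforehand from ZnCl2 and NaBH4), Et2O/CH2Cl2, −20 → 0 °C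
Reagents that add atoms: none
Why: Chelation-controlled reduction, with zinc bridging the ketone and lactone carbonyls and hydride entering from the side of the C3 hydrogen away from the C4 branch, gives the syn (S)-carbinol as with α-substituted β-keto esters.

Step 11
Reactants: 19 (3S,4R)-3-[(S)-ArB(hydroxy)methyl]-4-[(S)-ArA(OTBS)methyl]dihydrofuran-2(3H)-one
Product: 20 (3S,4R)-3-[(S)-ArB(OTBS)methyl]-4-[(S)-ArA(OTBS)methyl]dihydrofuran-2(3H)-one
Conditions: TBSOTf, 2,6-lutidine, CH2Cl2, 0 °C → rt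
Reagents that add atoms: tert-butyldimethylsilyl triflate, CC(C)(C)[Si](C)(C)OS(=O)(=O)C(F)(F)F
Why: Silyl ether formation removes the last free secondary alcohol, so that retro-aldol during reduction and any selectivity problem during sulfonylation are excluded.

Step 12
Reactants: 20 (3S,4R)-3-[(S)-ArB(OTBS)methyl]-4-[(S)-ArA(OTBS)methyl]dihydrofuran-2(3H)-one
Product: 21 (2R,3R)-2-[(S)-ArB(OTBS)methyl]-3-[(S)-ArA(OTBS)methyl]butane-1,4-diol
Conditions: LiAlH4, THF, 0 °C
Reagents that add atoms: none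
Why: Hydride reduction of the lactone to the 1,4-diol leaves silyl and benzyl ethers alone, and no stereocentre is any longer α to a carbonyl.

Step 13
Reactants: 21 (2R,3R)-2-[(S)-ArB(OTBS)methyl]-3-[(S)-ArA(OTBS)methyl]butane-1,4-diol
Product: 22 (2R,3R)-2-[(S)-ArB(OTBS)methyl]-3-[(S)-ArA(OTBS)methyl]butane-1,4-diyl dimethanesulfonate
Conditions: MsCl (3 equiv), Et3N (4 equiv), CH2Cl2, −10 → 0 °C
Reagents that add atoms: methanesulfonyl chloride, CS(=O)(=O)Cl
Why: Fast sulfonylation of both primary alcohols with excess reagent outruns cyclisation of a mono-mesylate to the unwanted 3,4-disubstituted tetrahydrofuran.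

Step 14
Reactants: 22 (2R,3R)-2-[(S)-ArB(OTBS)methyl]-3-[(S)-ArA(OTBS)methyl]butane-1,4-diyl dimethanesulfonate
Product: 25 (1S,3aR,4S,6aR)-1-ArA-4-ArB-tetrahydro-1H,3H-furo[3,4-c]furan, via ring B mesylate 23 (not isolated), via ring A mesylate 24 (not isolated)
Conditions: Bu4NF (4 equiv), THF, 0 → 40 °C
Reagents that add atoms: none
Why: Fluoride desilylation frees each benzylic alkoxide, which closes its ring by intramolecular Williamson etherification (5-exo-tet SN2 at the primary mesylate, the four-membered alternative being far slower), so both benzylic centres keep their configuration and the cis-fused exo,exo-furofuran results whichever ring closes first.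

Step 15
Reactants: 25 (1S,3aR,4S,6aR)-1-ArA-4-ArB-tetrahydro-1H,3H-furo[3,4-c]furan
Product: 26 4-[(1S,3aR,4S,6aR)-4-(3-hydroxy-4,5-dimethoxyphenyl)tetrahydro-1H,3H-furo[3,4-c]furan-1-yl]-2-methoxyphenol (target)
Conditions: H2 (1 atm), Pd/C (10 wt% palladium on carbon), EtOAc, rt, stopped at full conversion
Reagents that add atoms: none
Why: Hydrogenolysis of the two aryl benzyl ethers is much faster than cleavage of the dialkyl benzylic C–O bonds of the furofuran in neutral EtOAc, so the diphenol is released with all four stereocentres intact.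

**Compound list**

1 | (S)-4-benzyloxazolidin-2-one | O=C1N[C@@H](Cc2ccccc2)CO1 | starting material
2 | pent-4-enoyl chloride | C=CCCC(=O)Cl | starting material
3 | N-lithio derivative of 1 (lithium (S)-4-benzyl-2-oxooxazolidin-3-ide) | [Li]N1C(=O)OC[C@@H]1Cc1ccccc1 | intermediate
4 | (S)-4-benzyl-3-(pent-4-enoyl)oxazolidin-2-one | C=CCCC(=O)N1C(=O)OC[C@@H]1Cc1ccccc1 | intermediate
5 | 4-(benzyloxy)-3-methoxybenzaldehyde | COc1cc(C=O)ccc1OCc1ccccc1 | starting material
6 | Z-dibutylboron enolate of 4, (S)-4-benzyl-3-[(1Z)-1-(dibutylboranyloxy)penta-1,4-dien-1-yl]oxazolidin-2-one | C=CC/C=C(\OB(CCCC)CCCC)N1C(=O)OC[C@@H]1Cc1ccccc1 | intermediate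
7 | (S)-4-benzyl-3-{(2S)-2-[(S)-ArA(hydroxy)methyl]pent-4-enoyl}oxazolidin-2-one | COc1cc([C@@H](O)[C@H](CC=C)C(=O)N2C(=O)OC[C@@H]2Cc2ccccc2)ccc1OCc1ccccc1 | intermediate
8 | (S)-4-benzyl-3-{(2S)-2-[(S)-ArA(OTBS)methyl]pent-4-enoyl}oxazolidin-2-one | COc1cc([C@@H](O[Si](C)(C)C(C)(C)C)[C@H](CC=C)C(=O)N2C(=O)OC[C@@H]2Cc2ccccc2)ccc1OCc1ccccc1 | intermediate
9 | (2R)-2-[(S)-ArA(OTBS)methyl]pent-4-en-1-ol | COc1cc([C@@H](O[Si](C)(C)C(C)(C)C)[C@H](CC=C)CO)ccc1OCc1ccccc1 | intermediate
10 | (4R)-4-[(S)-ArA(OTBS)methyl]pentane-1,2,5-triol (both C2 epimers) | COc1cc([C@@H](O[Si](C)(C)C(C)(C)C)[C@H](CC(O)CO)CO)ccc1OCc1ccccc1 | intermediate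
11 | (3R)-3-[(S)-ArA(OTBS)methyl]-4-hydroxybutanal | COc1cc([C@@H](O[Si](C)(C)C(C)(C)C)[C@H](CC=O)CO)ccc1OCc1ccccc1 | intermediate
12 | (4R)-4-[(S)-ArA(OTBS)methyl]tetrahydrofuran-2-ol (both anomers) | COc1cc([C@@H](O[Si](C)(C)C(C)(C)C)[C@H]2COC(O)C2)ccc1OCc1ccccc1 | intermediate
13 | (4R)-4-[(S)-ArA(OTBS)methyl]dihydrofuran-2(3H)-one | COc1cc([C@@H](O[Si](C)(C)C(C)(C)C)[C@H]2COC(=O)C2)ccc1OCc1ccccc1 | intermediate
14 | 3-hydroxy-4,5-dimethoxybenzaldehyde | COc1cc(C=O)cc(O)c1OC | starting material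
15 | 3-(benzyloxy)-4,5-dimethoxybenzaldehyde | COc1cc(C=O)cc(OCc2ccccc2)c1OC | intermediate
16 | lithium enolate of 13 | COc1cc([C@@H](O[Si](C)(C)C(C)(C)C)[C@H]2COC(O[Li])=C2)ccc1OCc1ccccc1 | intermediate
17 | (3S,4R)-3-[ArB(hydroxy)methyl]-4-[(S)-ArA(OTBS)methyl]dihydrofuran-2(3H)-one (both carbinol epimers) | COc1cc([C@@H](O[Si](C)(C)C(C)(C)C)[C@H]2COC(=O)[C@@H]2C(O)c2cc(OCc3ccccc3)c(OC)c(OC)c2)ccc1OCc1ccccc1 | intermediate
18 | (3S,4R)-3-[3-(benzyloxy)-4,5-dimethoxybenzoyl]-4-[(S)-ArA(OTBS)methyl]dihydrofuran-2(3H)-one | COc1cc([C@@H](O[Si](C)(C)C(C)(C)C)[C@H]2COC(=O)[C@@H]2C(=O)c2cc(OCc3ccccc3)c(OC)c(OC)c2)ccc1OCc1ccccc1 | intermediate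
19 | (3S,4R)-3-[(S)-ArB(hydroxy)methyl]-4-[(S)-ArA(OTBS)methyl]dihydrofuran-2(3H)-one | COc1cc([C@@H](O[Si](C)(C)C(C)(C)C)[C@H]2COC(=O)[C@@H]2[C@H](O)c2cc(OCc3ccccc3)c(OC)c(OC)c2)ccc1OCc1ccccc1 | intermediate
20 | (3S,4R)-3-[(S)-ArB(OTBS)methyl]-4-[(S)-ArA(OTBS)methyl]dihydrofuran-2(3H)-one | COc1cc([C@@H](O[Si](C)(C)C(C)(C)C)[C@H]2COC(=O)[C@@H]2[C@H](O[Si](C)(C)C(C)(C)C)c2cc(OCc3ccccc3)c(OC)c(OC)c2)ccc1OCc1ccccc1 | intermediate
21 | (2R,3R)-2-[(S)-ArB(OTBS)methyl]-3-[(S)-ArA(OTBS)methyl]butane-1,4-diol | COc1cc([C@@H](O[Si](C)(C)C(C)(C)C)[C@@H](CO)[C@H](CO)[C@H](O[Si](C)(C)C(C)(C)C)c2cc(OCc3ccccc3)c(OC)c(OC)c2)ccc1OCc1ccccc1 | intermediate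
22 | (2R,3R)-2-[(S)-ArB(OTBS)methyl]-3-[(S)-ArA(OTBS)methyl]butane-1,4-diyl dimethanesulfonate | COc1cc([C@@H](O[Si](C)(C)C(C)(C)C)[C@@H](COS(C)(=O)=O)[C@H](COS(C)(=O)=O)[C@H](O[Si](C)(C)C(C)(C)C)c2cc(OCc3ccccc3)c(OC)c(OC)c2)ccc1OCc1ccccc1 | intermediate
23 | ring B closed first: {(2S,3R,4R)-2-ArB-4-[(S)-ArA(OTBS)methyl]tetrahydrofuran-3-yl}methyl methanesulfonate | COc1cc([C@@H](O[Si](C)(C)C(C)(C)C)[C@H]2CO[C@H](c3cc(OCc4ccccc4)c(OC)c(OC)c3)[C@H]2COS(C)(=O)=O)ccc1OCc1ccccc1 | intermediate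
24 | ring A closed first: {(2S,3R,4R)-2-ArA-4-[(S)-ArB(OTBS)methyl]tetrahydrofuran-3-yl}methyl methanesulfonate | COc1cc([C@H]2OC[C@H]([C@H](O[Si](C)(C)C(C)(C)C)c3cc(OCc4ccccc4)c(OC)c(OC)c3)[C@@H]2COS(C)(=O)=O)ccc1OCc1ccccc1 | intermediate
25 | (1S,3aR,4S,6aR)-1-ArA-4-ArB-tetrahydro-1H,3H-furo[3,4-c]furan | COc1cc([C@H]2OC[C@H]3[C@@H]2CO[C@@H]3c2cc(OCc4ccccc4)c(OC)c(OC)c2)ccc1OCc1ccccc1 | intermediate
26 | 4-[(1S,3aR,4S,6aR)-4-(3-hydroxy-4,5-dimethoxyphenyl)tetrahydro-1H,3H-furo[3,4-c]furan-1-yl]-2-methoxyphenol | COc1cc([C@H]2OC[C@H]3[C@@H]2CO[C@@H]3c2cc(O)c(OC)c(OC)c2)ccc1O | target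

**Totals and risks**

Total step count: 15. Longest linear sequence: 14 steps (1 → 26 through steps 1–6 and 8–15); step 7 is a one-step side branch.

Most likely to fail, step 8 (aldol of the lactone enolate: stalling or retro-aldol). The fallback sets out from 13 and 15 and comes back at 18. It makes the same bond as a crossed Claisen C-acylation. Aldehyde 15 is oxidised (NaClO2, NaH2PO4, 2-methyl-2-butene, t-BuOH/H2O) to 3-(benzyloxy)-4,5-dimethoxybenzoic acid F1. F1 is activated with 1,1'-carbonyldiimidazole in THF to [3-(benzyloxy)-4,5-dimethoxyphenyl](1H-imidazol-1-yl)methanone F2. Lithium enolate 16, made from 13 with 2.2 equiv LiN(SiMe3)2 in THF at −78 °C, is C-acylated by F2 to give keto lactone 18 directly, so 17 and step 9 are bypassed.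

Most likely to fail, step 10 (diastereoselectivity of the chelation-controlled reduction). The fallback sets out from 18 and comes back at 19. It replaces substrate control by catalyst control: Noyori transfer hydrogenation with RuCl[(S,S)-TsDPEN](p-cymene) (2 mol%) and HCO2H/Et3N 5:2 in CH2Cl2 at rt. This catalyst reduces aryl ketones in the sense that gives the (S)-carbinol. The labile C3 stays trans to the C4 branch. New compounds: none F0.

Most likely to fail, step 14 (fluoride attacking the primary mesylates before both silyl ethers are cleaved). The fallback sets out from 21 and comes back at 25. It reverses the order of deprotection and activation. Bu4NF in THF at rt removes both silyl groups from 21 to give the tetraol (1S,2R,3R,4S)-1-ArA-4-ArB-2,3-bis(hydroxymethyl)butane-1,4-diol F3. MsCl (2.5 equiv) in pyridine at 0 °C → rt then mesylates the two primary hydroxyls, and each benzylic hydroxyl displaces its δ-mesylate in the same pot to give 25, so 22–24 are bypassed.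

**Further compounds**

F1 | step 8 | 3-(benzyloxy)-4,5-dimethoxybenzoic acid | COc1cc(C(=O)O)cc(OCc2ccccc2)c1OC
F2 | step 8 | [3-(benzyloxy)-4,5-dimethoxyphenyl](1H-imidazol-1-yl)methanone | COc1cc(C(=O)n2ccnc2)cc(OCc2ccccc2)c1OC
F0 | step 10 | none | none
F3 | step 14 | (1S,2R,3R,4S)-1-ArA-4-ArB-2,3-bis(hydroxymethyl)butane-1,4-diol | COc1cc([C@@H](O)[C@@H](CO)[C@H](CO)[C@H](O)c2cc(OCc3ccccc3)c(OC)c(OC)c2)ccc1OCc1ccccc1
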